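## Retrosynthetic overview

1. The target comes from acid removal of six MOM ethers, preceded by a Heck coupling of a ring D bromide with an aryl vinyl ketone, preceded by release of the C4 ketone from an exocyclic C4=CH2 group (OsO4/NaIO4).
2. Ring C is the only ring to be built, and it is closed through the aryl ether bond O1–C8a by copper-catalysed intramolecular O-arylation of the C2 alcohol with a ring A iodide.
3. The strategy rests on the O1–C2–C3–C4(=O) array of ring C: its open form is a β-hydroxy ketone with an acidic C3–H (α to C4=O, benzylic to ring D), so C4 is carried as a 1,1-disubstituted alkene until ring C exists, which removes retro-aldol cleavage, dehydration and C3 epimerisation.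
4. The C2–C3 bond and both stereocentres come from an anti-selective asymmetric chromium allylation of 4-(methoxymethoxy)benzaldehyde with an (E)-2,3-diarylallyl bromide, itself made by a Perkin condensation of the ring A arylacetic acid with the ring D aldehyde.
5. Ring A needs its two oxygens ortho and para to the carbon substituent and the iodide meta to both, a pattern that iodination of a 3,5-dioxygenated phenylacetate cannot give; it is therefore built from 1-iodo-3,5-dimethoxybenzene by formylation para to a methoxy group and one-carbon homologation. Rings A, B, D and the chalcone ring are bought as arenes; ring C is formed in step 13.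

Key step: step 13

Assumption: the (R,R) ligand of the allylation step is taken to direct addition to the Re face of the aldehyde, which gives the (1R,2S) homoallylic alcohol. The sense of induction cannot be predicted for this allyl bromide, so the configuration of a first sample would be assigned by MTPA ester analysis and the (S,S) antipode used if the sense is opposite.

## Route

Step 1
Reactants: 1 1-iodo-3,5-dimethoxybenzene
Product: 3 2-iodo-4,6-dimethoxybenzaldehyde, via iminium chloride 2 (not isolated)
Conditions: POCl3, DMF, 0 °C to 90 °C; then ice-water, aq. NaOH to pH 7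
Reagents that add atoms: N,N-dimethylformamide, CN(C)C=O; water, O
Why: Vilsmeier–Haack formylation, in which the chloroiminium ion should attack para to one methoxy group and ortho to the other (next to iodine) rather than the hindered position between the two methoxy groups, and hydrolysis of the iminium salt gives the aldehyde.

Step 2
Reactants: 3 2-iodo-4,6-dimethoxybenzaldehyde
Product: 4 2,4-dihydroxy-6-iodobenzaldehyde
Conditions: BBr3, CH2Cl2, −78 °C to rt; then H2O
Reagents that add atoms: none
Why: Lewis acid cleavage of aryl methyl ethers (bromide attacks the methyl group of the boron-complexed ether), which frees both phenols so that they can be re-protected as acid-labile MOM ethers; the aryl iodide and the aldehyde are inert.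

Step 3
Reactants: 4 2,4-dihydroxy-6-iodobenzaldehyde
Product: 5 2-iodo-4,6-bis(methoxymethoxy)benzaldehyde
Conditions: NaH, MOMCl, DMF, 0 °C to rt
Reagents that add atoms: chloromethyl methyl ether, COCCl
Why: Williamson-type O-alkylation of both phenoxides, the excess of base and MOMCl also capturing the hydrogen-bonded ortho phenol.

Step 4
Reactants: 5 2-iodo-4,6-bis(methoxymethoxy)benzaldehyde
Product: 7 2-[2-iodo-4,6-bis(methoxymethoxy)phenyl]acetonitrile, via N-(1-tosylvinyl)formamide 6 (not isolated)
Conditions: TosMIC, t-BuOK, DME, −40 °C; then MeOH, 65 °C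
Reagents that add atoms: p-toluenesulfonylmethyl isocyanide, Cc1ccc(cc1)S(=O)(=O)C[N+]#[C-]
Why: van Leusen reductive cyanation, in which the TosMIC anion adds to the aldehyde, the oxazoline opens to the N-(1-tosylvinyl)formamide, and methanolysis removes the formyl group and expels sulfinate to leave the homologated nitrile; MOM ethers and the aryl iodide tolerate alkoxide bases.

Step 5
Reactants: 7 2-[2-iodo-4,6-bis(methoxymethoxy)phenyl]acetonitrile
Product: 8 2-[2-iodo-4,6-bis(methoxymethoxy)phenyl]acetic acid
Conditions: KOH, EtOH/H2O, 85 °C; then cold aq. KHSO4 to pH 4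
Reagents that add atoms: water, O; potassium hydroxide, [K+].[OH-]
Why: base hydrolysis of the nitrile through the primary amide to the carboxylate, under which MOM ethers and the aryl iodide are stable; brief cold acidification to pH 4 should not touch the acetals.

Step 6
Reactants: 9 5-bromo-2-hydroxybenzaldehyde
Product: 10 5-bromo-2-(methoxymethoxy)benzaldehyde
Conditions: NaH, MOMCl, DMF, 0 °C to rt
Reagents that add atoms: chloromethyl methyl ether, COCCl
Why: Williamson-type O-alkylation of the phenoxide, which also blocks the coumarin closure that a free ortho phenol would undergo in the next step.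

Step 7
Reactants: 8 2-[2-iodo-4,6-bis(methoxymethoxy)phenyl]acetic acid; 10 5-bromo-2-(methoxymethoxy)benzaldehyde
Product: 12 (E)-3-[5-bromo-2-(methoxymethoxy)phenyl]-2-[2-iodo-4,6-bis(methoxymethoxy)phenyl]prop-2-enoic acid, via mixed acetic anhydride 11 (not isolated)
Conditions: Ac2O, Et3N, 100 °C; then H2O, 60 °C
Reagents that add atoms: none
Why: Perkin condensation, in which the mixed anhydride of 8 enolises, adds to the aldehyde, and elimination of acetate gives the favoured (E)-acid with the two aryl groups cis and the carboxyl trans to ring D, the geometry that later places ring D trans to the CH2 group of the allyl reagent; the Et3N buffer should keep the MOM ethers intact.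

Step 8
Reactants: 12 (E)-3-[5-bromo-2-(methoxymethoxy)phenyl]-2-[2-iodo-4,6-bis(methoxymethoxy)phenyl]prop-2-enoic acid
Product: 13 methyl (E)-3-[5-bromo-2-(methoxymethoxy)phenyl]-2-[2-iodo-4,6-bis(methoxymethoxy)phenyl]prop-2-enoate
Conditions: MeI, K2CO3, DMF, rt
Reagents that add atoms: iodomethane, CI
Why: SN2 O-alkylation of the carboxylate, which avoids acid and does not disturb the alkene geometry.

Step 9
Reactants: 13 methyl (E)-3-[5-bromo-2-(methoxymethoxy)phenyl]-2-[2-iodo-4,6-bis(methoxymethoxy)phenyl]prop-2-enoate
Product: 14 (E)-3-[5-bromo-2-(methoxymethoxy)phenyl]-2-[2-iodo-4,6-bis(methoxymethoxy)phenyl]prop-2-en-1-ol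
Conditions: i-Bu2AlH, CH2Cl2, −78 °C to −20 °C; aq. potassium sodium tartrate
Reagents that add atoms: none
Why: 1,2-reduction of the conjugated ester by the aluminium hydride to the allylic alcohol, without conjugate reduction and without attack on the aryl halides at low temperature.

Step 10
Reactants: 14 (E)-3-[5-bromo-2-(methoxymethoxy)phenyl]-2-[2-iodo-4,6-bis(methoxymethoxy)phenyl]prop-2-en-1-ol
Product: 15 (E)-3-[5-bromo-2-(methoxymethoxy)phenyl]-2-[2-iodo-4,6-bis(methoxymethoxy)phenyl]prop-2-enyl bromide
Conditions: CBr4, PPh3, CH2Cl2, 0 °C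
Reagents that add atoms: carbon tetrabromide, BrC(Br)(Br)Br
Why: Appel reaction, in which bromide displaces the alkoxyphosphonium group at the primary carbon under neutral conditions that spare the MOM ethers; the bromide would be used without storage.

Step 11
Reactants: 16 4-hydroxybenzaldehyde
Product: 17 4-(methoxymethoxy)benzaldehyde
Conditions: NaH, MOMCl, DMF, 0 °C to rt
Reagents that add atoms: chloromethyl methyl ether, COCCl
Why: Williamson-type O-alkylation of the phenoxide.

Step 12
Reactants: 15 (E)-3-[5-bromo-2-(methoxymethoxy)phenyl]-2-[2-iodo-4,6-bis(methoxymethoxy)phenyl]prop-2-enyl bromide; 17 4-(methoxymethoxy)benzaldehyde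
Product: 20 (1R,2S)-2-[5-bromo-2-(methoxymethoxy)phenyl]-3-[2-iodo-4,6-bis(methoxymethoxy)phenyl]-1-[4-(methoxymethoxy)phenyl]but-3-en-1-ol, via allylchromium dichloride 18 (not isolated), via trimethylsilyl ether 19 (not isolated)
Conditions: CrCl2 (10 mol %, nickel-free), (R,R)-3,6-diphenyl-1,8-bis(4-isopropyl-4,5-dihydrooxazol-2-yl)-9H-carbazole (12 mol %), Mn powder, i-Pr2NEt (30 mol %), Me3SiCl, THF, rt; then K2CO3 (cat.), MeOH, rt
Reagents that add atoms: none
Why: catalytic asymmetric Nozaki–Hiyama–Kishi allylation, in which divalent chromium turns the bromide into the (E)-allylchromium (ring D aryl trans to CH2Cr) that adds through its γ-carbon in a closed chair transition state with both aryl groups equatorial, setting the anti C1/C2 pair, while the chiral tridentate ligand on trivalent chromium selects the Re face of the aldehyde and so the (1R,2S) enantiomer; manganese and Me3SiCl turn the catalyst over and nickel-free chromium leaves the aryl iodide and bromide untouched.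

Step 13
Reactants: 20 (1R,2S)-2-[5-bromo-2-(methoxymethoxy)phenyl]-3-[2-iodo-4,6-bis(methoxymethoxy)phenyl]-1-[4-(methoxymethoxy)phenyl]but-3-en-1-ol
Product: 21 (2R,3S)-3-[5-bromo-2-(methoxymethoxy)phenyl]-5,7-bis(methoxymethoxy)-2-[4-(methoxymethoxy)phenyl]-4-methylenechroman
Conditions: CuI (10 mol %), 3,4,7,8-tetramethyl-1,10-phenanthroline (20 mol %), Cs2CO3 (2 equiv), toluene, 90–100 °C, argon
Reagents that add atoms: none
Why: Cs2CO3 generates the C2 alkoxide, which binds phenanthroline-ligated monovalent copper; oxidative addition of the ring A C–I bond gives a trivalent aryl(alkoxo)copper chelate, and reductive elimination forms O1–C8a. The closest known reaction type is the Ullmann-type copper-catalysed etherification of aliphatic alcohols with aryl iodides, which is established in its intramolecular form for chromans. Ring C closes in a six-membered mode, exo with respect to the C–I bond, through a seven-membered cupracycle, and the C4 alkene holds ring A and C3 close to the geometry required. No stereocentre is formed: C2 keeps its configuration because its C–O bond is never broken, and C3 is not acidic while C4 is an alkene and not a carbonyl. The step needs the ring A iodide to react and the ring D bromide to remain, which the faster oxidative addition of C–I and the intramolecular delivery of the alkoxide secure. It also needs the alkoxide to survive, which the methylene mask secures because no β-hydroxy ketone is present to cleave or dehydrate.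

Step 14
Reactants: 21 (2R,3S)-3-[5-bromo-2-(methoxymethoxy)phenyl]-5,7-bis(methoxymethoxy)-2-[4-(methoxymethoxy)phenyl]-4-methylenechroman
Product: 23 (2R,3S)-3-[5-bromo-2-(methoxymethoxy)phenyl]-5,7-bis(methoxymethoxy)-2-[4-(methoxymethoxy)phenyl]chroman-4-one, via 4-(hydroxymethyl)chroman-4-ol 22 (not isolated)
Conditions: OsO4 (4 mol %), NaIO4 (4 equiv), 2,6-lutidine (2 equiv), 1,4-dioxane/H2O 3:1, rt
Reagents that add atoms: osmium tetroxide, O=[Os](=O)(=O)=O; sodium periodate, [Na+].[O-]I(=O)(=O)=O
Why: Lemieux–Johnson oxidation, in which the only alkene is dihydroxylated and the diol is cleaved by periodate to the C4 ketone and formaldehyde; the lutidine buffer and room temperature should leave the MOM ethers and the now enolisable C3 untouched, and the trans arrangement fixed by C2 is the stable one.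

Step 15
Reactants: 24 2,4-dihydroxybenzaldehyde
Product: 25 2,4-bis(methoxymethoxy)benzaldehyde
Conditions: NaH, MOMCl, DMF, 0 °C to rt
Reagents that add atoms: chloromethyl methyl ether, COCCl
Why: Williamson-type O-alkylation of both phenoxides.

Step 16
Reactants: 25 2,4-bis(methoxymethoxy)benzaldehyde
Product: 26 1-[2,4-bis(methoxymethoxy)phenyl]prop-2-en-1-ol
Conditions: CH2=CHMgBr, THF, −78 °C to 0 °C; aq. NH4Cl
Reagents that add atoms: vinylmagnesium bromide, C=C[Mg]Br
Why: Grignard 1,2-addition to the aldehyde; the racemic carbinol centre is removed in the next step.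

Step 17
Reactants: 26 1-[2,4-bis(methoxymethoxy)phenyl]prop-2-en-1-ol
Product: 27 1-[2,4-bis(methoxymethoxy)phenyl]prop-2-en-1-one
Conditions: MnO2, CH2Cl2, rt
Reagents that add atoms: none
Why: MnO2 oxidation of an alcohol that is both allylic and benzylic under neutral conditions; the aryl vinyl ketone would be used at once to avoid polymerisation.

Step 18
Reactants: 23 (2R,3S)-3-[5-bromo-2-(methoxymethoxy)phenyl]-5,7-bis(methoxymethoxy)-2-[4-(methoxymethoxy)phenyl]chroman-4-one; 27 1-[2,4-bis(methoxymethoxy)phenyl]prop-2-en-1-one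
Product: 28 (2R,3S)-3-[5-[(E)-3-[2,4-bis(methoxymethoxy)phenyl]-3-oxoprop-1-enyl]-2-(methoxymethoxy)phenyl]-5,7-bis(methoxymethoxy)-2-[4-(methoxymethoxy)phenyl]chroman-4-one
Conditions: Pd(OAc)2 (5 mol %), P(o-tol)3 (10 mol %), n-Bu4NBr, NaHCO3, DMF, 80 °C
Reagents that add atoms: none
Why: Mizoroki–Heck reaction, in which zerovalent palladium formed in the flask inserts into the only remaining carbon–halogen bond, syn-carbopalladation at the terminal carbon of the enone and syn-β-hydride elimination give the (E)-chalcone; solid NaHCO3 should be too weak to open the chromanone by β-elimination, and C3, if it enolised, would return to the trans arrangement fixed by C2.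

Step 19
Reactants: 28 (2R,3S)-3-[5-[(E)-3-[2,4-bis(methoxymethoxy)phenyl]-3-oxoprop-1-enyl]-2-(methoxymethoxy)phenyl]-5,7-bis(methoxymethoxy)-2-[4-(methoxymethoxy)phenyl]chroman-4-one
Product: 29 (2R,3S)-3-[5-[(E)-3-(2,4-dihydroxyphenyl)-3-oxoprop-1-enyl]-2-hydroxyphenyl]-5,7-dihydroxy-2-(4-hydroxyphenyl)chroman-4-one
Conditions: 3 M aq. HCl, MeOH/THF, 40–45 °C
Reagents that add atoms: none
Why: acid-catalysed acetal cleavage removes all six MOM ethers as dimethoxymethane; the hydrogen-bonded 5-hydroxy-4-ketone and the 2'-hydroxychalcone should tolerate dilute methanolic HCl, and the low temperature is chosen to avoid cyclodehydration of the ring D phenol onto C4 and opening of ring C at C2.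

## Compound list

1 | 1-iodo-3,5-dimethoxybenzene | COc1cc(I)cc(OC)c1 | starting material
2 | (2-iodo-4,6-dimethoxybenzylidene)dimethyliminium chloride | C[N+](C)=Cc1c(I)cc(OC)cc1OC.[Cl-] | intermediate
3 | 2-iodo-4,6-dimethoxybenzaldehyde | O=Cc1c(I)cc(OC)cc1OC | intermediate
4 | 2,4-dihydroxy-6-iodobenzaldehyde | O=Cc1c(I)cc(O)cc1O | intermediate
5 | 2-iodo-4,6-bis(methoxymethoxy)benzaldehyde | O=Cc1c(I)cc(OCOC)cc1OCOC | intermediate
6 | N-[2-[2-iodo-4,6-bis(methoxymethoxy)phenyl]-1-(4-methylphenylsulfonyl)ethenyl]formamide (alkene geometry not defined) | O=CNC(=Cc1c(I)cc(OCOC)cc1OCOC)S(=O)(=O)c1ccc(C)cc1 | intermediate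
7 | 2-[2-iodo-4,6-bis(methoxymethoxy)phenyl]acetonitrile | N#CCc1c(I)cc(OCOC)cc1OCOC | intermediate
8 | 2-[2-iodo-4,6-bis(methoxymethoxy)phenyl]acetic acid | OC(=O)Cc1c(I)cc(OCOC)cc1OCOC | intermediate
9 | 5-bromo-2-hydroxybenzaldehyde (5-bromosalicylaldehyde) | O=Cc1cc(Br)ccc1O | starting material
10 | 5-bromo-2-(methoxymethoxy)benzaldehyde | O=Cc1cc(Br)ccc1OCOC | intermediate
11 | acetic (E)-3-[5-bromo-2-(methoxymethoxy)phenyl]-2-[2-iodo-4,6-bis(methoxymethoxy)phenyl]prop-2-enoic anhydride | CC(=O)OC(=O)/C(c1c(I)cc(OCOC)cc1OCOC)=C/c1cc(Br)ccc1OCOC | intermediate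
12 | (E)-3-[5-bromo-2-(methoxymethoxy)phenyl]-2-[2-iodo-4,6-bis(methoxymethoxy)phenyl]prop-2-enoic acid | OC(=O)/C(c1c(I)cc(OCOC)cc1OCOC)=C/c1cc(Br)ccc1OCOC | intermediate
13 | methyl (E)-3-[5-bromo-2-(methoxymethoxy)phenyl]-2-[2-iodo-4,6-bis(methoxymethoxy)phenyl]prop-2-enoate | COC(=O)/C(c1c(I)cc(OCOC)cc1OCOC)=C/c1cc(Br)ccc1OCOC | intermediate
14 | (E)-3-[5-bromo-2-(methoxymethoxy)phenyl]-2-[2-iodo-4,6-bis(methoxymethoxy)phenyl]prop-2-en-1-ol | OC/C(c1c(I)cc(OCOC)cc1OCOC)=C/c1cc(Br)ccc1OCOC | intermediate
15 | (E)-3-[5-bromo-2-(methoxymethoxy)phenyl]-2-[2-iodo-4,6-bis(methoxymethoxy)phenyl]prop-2-enyl bromide | BrC/C(c1c(I)cc(OCOC)cc1OCOC)=C/c1cc(Br)ccc1OCOC | intermediate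
16 | 4-hydroxybenzaldehyde | O=Cc1ccc(O)cc1 | starting material
17 | 4-(methoxymethoxy)benzaldehyde | O=Cc1ccc(OCOC)cc1 | intermediate
18 | [(E)-3-[5-bromo-2-(methoxymethoxy)phenyl]-2-[2-iodo-4,6-bis(methoxymethoxy)phenyl]prop-2-enyl]chromium dichloride (trivalent chromium, chiral ligand omitted) | Cl[Cr](Cl)C/C(c1c(I)cc(OCOC)cc1OCOC)=C/c1cc(Br)ccc1OCOC | intermediate
19 | (1R,2S)-2-[5-bromo-2-(methoxymethoxy)phenyl]-3-[2-iodo-4,6-bis(methoxymethoxy)phenyl]-1-[4-(methoxymethoxy)phenyl]but-3-en-1-yl trimethylsilyl ether | C=C(c1c(I)cc(OCOC)cc1OCOC)[C@@H](c1cc(Br)ccc1OCOC)[C@@H](O[Si](C)(C)C)c1ccc(OCOC)cc1 | intermediate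
20 | (1R,2S)-2-[5-bromo-2-(methoxymethoxy)phenyl]-3-[2-iodo-4,6-bis(methoxymethoxy)phenyl]-1-[4-(methoxymethoxy)phenyl]but-3-en-1-ol | C=C(c1c(I)cc(OCOC)cc1OCOC)[C@@H](c1cc(Br)ccc1OCOC)[C@@H](O)c1ccc(OCOC)cc1 | intermediate
21 | (2R,3S)-3-[5-bromo-2-(methoxymethoxy)phenyl]-5,7-bis(methoxymethoxy)-2-[4-(methoxymethoxy)phenyl]-4-methylenechroman | Brc1ccc(OCOC)c([C@@H]2C(=C)c3c(OCOC)cc(OCOC)cc3O[C@H]2c2ccc(OCOC)cc2)c1 | intermediate
22 | (2R,3S)-3-[5-bromo-2-(methoxymethoxy)phenyl]-4-(hydroxymethyl)-5,7-bis(methoxymethoxy)-2-[4-(methoxymethoxy)phenyl]chroman-4-ol (C4 not controlled) | Brc1ccc(OCOC)c([C@@H]2C(O)(CO)c3c(OCOC)cc(OCOC)cc3O[C@H]2c2ccc(OCOC)cc2)c1 | intermediate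
23 | (2R,3S)-3-[5-bromo-2-(methoxymethoxy)phenyl]-5,7-bis(methoxymethoxy)-2-[4-(methoxymethoxy)phenyl]chroman-4-one | Brc1ccc(OCOC)c([C@@H]2C(=O)c3c(OCOC)cc(OCOC)cc3O[C@H]2c2ccc(OCOC)cc2)c1 | intermediate
24 | 2,4-dihydroxybenzaldehyde | O=Cc1ccc(O)cc1O | starting material
25 | 2,4-bis(methoxymethoxy)benzaldehyde | O=Cc1ccc(OCOC)cc1OCOC | intermediate
26 | 1-[2,4-bis(methoxymethoxy)phenyl]prop-2-en-1-ol (racemic) | C=CC(O)c1ccc(OCOC)cc1OCOC | intermediate
27 | 1-[2,4-bis(methoxymethoxy)phenyl]prop-2-en-1-one | C=CC(=O)c1ccc(OCOC)cc1OCOC | intermediate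
28 | (2R,3S)-3-[5-[(E)-3-[2,4-bis(methoxymethoxy)phenyl]-3-oxoprop-1-enyl]-2-(methoxymethoxy)phenyl]-5,7-bis(methoxymethoxy)-2-[4-(methoxymethoxy)phenyl]chroman-4-one | O=C(/C=C/c1ccc(OCOC)c([C@@H]2C(=O)c3c(OCOC)cc(OCOC)cc3O[C@H]2c2ccc(OCOC)cc2)c1)c1ccc(OCOC)cc1OCOC | intermediate
29 | (2R,3S)-3-[5-[(E)-3-(2,4-dihydroxyphenyl)-3-oxoprop-1-enyl]-2-hydroxyphenyl]-5,7-dihydroxy-2-(4-hydroxyphenyl)chroman-4-one | O=C(/C=C/c1ccc(O)c([C@@H]2C(=O)c3c(O)cc(O)cc3O[C@H]2c2ccc(O)cc2)c1)c1ccc(O)cc1O | target

## Step count and risks

Total step count: 19. Longest linear sequence: 14 steps (steps 1–5, 7–10, 12–14, 18, 19).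

Steps most likely to fail:

**Step 13 (copper etherification).** Reductive elimination at the hindered secondary alkoxide may be slow, so that the C–I bond is merely reduced. At the temperature needed, the caesium alkoxide may also fragment by retro-allylation to the aldehyde and a diaryl-stabilised allyl anion, or the exocyclic alkene may migrate into ring C. The fallback sets out from 20 and moves the ring closure to palladium: Pd(OAc)2, 2-(di-tert-butylphosphino)-1,1'-binaphthyl, Cs2CO3, toluene, 60 °C. Zerovalent palladium should insert into C–I in preference to C–Br, the alkoxide displaces iodide on divalent palladium, and C–O reductive elimination, driven by the bulky phosphine, closes ring C at a temperature at which the alkoxide should not fragment. It comes back to the route at 21 and makes no new compound (F0).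

**Step 12 (asymmetric chromium allylation).** Facial selectivity at the aldehyde may be poor with this hindered β,γ-diaryl allylchromium, the anti preference may erode if the allylchromium equilibrates between its alkene isomers, and MOM groups may be lost to adventitious silyl halide. The fallback sets out from 15 and 17 and uses an indium-mediated Barbier allylation (In powder, DMF, rt), which passes through the same closed chair without silyl chloride and should give the racemic anti alcohol. This is 20 together with its enantiomer (1S,2R)-2-[5-bromo-2-(methoxymethoxy)phenyl]-3-[2-iodo-4,6-bis(methoxymethoxy)phenyl]-1-[4-(methoxymethoxy)phenyl]but-3-en-1-ol F1. The two would be separated by preparative chromatography on a chiral stationary phase (amylose tris(3,5-dimethylphenylcarbamate)), and the (1R,2S) component comes back to the route as 20.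

**Step 18 (Heck coupling).** The base may open the chromanone by β-elimination of the ring C aryl ether, with loss of both stereocentres; the aryl vinyl ketone may polymerise; and oxidative addition into the electron-rich bromide may be slow. The fallback sets out from 23 with a Stille vinylation under neutral conditions (Pd(PPh3)4, tributyl(vinyl)stannane, toluene, 100 °C) to give the styrene (2R,3S)-3-[5-ethenyl-2-(methoxymethoxy)phenyl]-5,7-bis(methoxymethoxy)-2-[4-(methoxymethoxy)phenyl]chroman-4-one F2. Cross-metathesis of F2 with 27 (second-generation Hoveyda–Grubbs catalyst, CH2Cl2, 40 °C) should then give the (E)-enone, and the route is rejoined at 28.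

## Further compounds

F0 | step 13 | none | none
F1 | step 12 | (1S,2R)-2-[5-bromo-2-(methoxymethoxy)phenyl]-3-[2-iodo-4,6-bis(methoxymethoxy)phenyl]-1-[4-(methoxymethoxy)phenyl]but-3-en-1-ol | C=C(c1c(I)cc(OCOC)cc1OCOC)[C@H](c1cc(Br)ccc1OCOC)[C@H](O)c1ccc(OCOC)cc1
F2 | step 18 | (2R,3S)-3-[5-ethenyl-2-(methoxymethoxy)phenyl]-5,7-bis(methoxymethoxy)-2-[4-(methoxymethoxy)phenyl]chroman-4-one | C=Cc1ccc(OCOC)c([C@@H]2C(=O)c3c(OCOC)cc(OCOC)cc3O[C@H]2c2ccc(OCOC)cc2)c1
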